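The cyclohexene ring (C1 = aryl-bearing CH, C2=C3 the olefin, C6 the quaternary carbon) is cut at C2=C3 and C5–C6, giving but-3-en-2-one and a three-carbon bis-nucleophile. The feature used is that C1 lies between C6 and C2: as a ketimine carbon it makes first C6, then C2 an enamine carbon. Racemic (E)-5-aryl-3-methylpent-4-en-2-one is condensed with enantiopure 1-phenylethylamine; the conjugated secondary enamine adds to the enone (C5–C6, quaternary centre fixed from a racemate) and the new methyl enamine closes on the side-chain ketone with loss of water (C2=C3), all in one flask. C1=O is then reduced and replaced by the second coumarin with inversion.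

Key step: step 4

Step 1
Reactants: 1 5-bromo-2-hydroxy-4-methoxybenzaldehyde; 2 ethyl (triphenylphosphoranylidene)acetate
Product: 4 6-bromo-7-methoxy-2H-chromen-2-one, via ethyl hydroxycinnamate 3 (not isolated)
Conditions: N,N-diethylaniline, reflux
Reagents that add atoms: none
Why: Wittig olefination followed by thermal E/Z isomerization and lactonization of the ortho-hydroxycinnamate should close the coumarin and leave the bromide at C6 for both later couplings.

Step 2
Reactants: 5 (E)-but-2-en-1-ylmagnesium chloride; 6 N-methoxy-N-methylacetamide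
Product: 8 rac-3-methylpent-4-en-2-one, via chloromagnesium hemiaminal 7 (not isolated)
Conditions: THF, −78 → −20 °C; cold aq NH4Cl
Reagents that add atoms: none
Why: Weinreb ketone synthesis in which the allylic Grignard reagent should react at its γ-carbon and the chelated tetrahedral adduct blocks a second addition, so the β,γ-unsaturated ketone is released only on cold, weakly acidic work-up.

Step 3
Reactants: 4 6-bromo-7-methoxy-2H-chromen-2-one; 8 rac-3-methylpent-4-en-2-one
Product: 9 rac-(E)-5-(7-methoxy-2-oxo-2H-chromen-6-yl)-3-methylpent-4-en-2-one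
Conditions: 8 (2.5 equiv), Pd(OAc)2 (5 mol %), P(o-tol)3 (10 mol %), Bu4NCl, NaHCO3, DMF, 80 °C
Reagents that add atoms: none
Why: Heck reaction at the terminal olefin carbon with β-hydride elimination toward the benzylic position should give the E-styrene, and any drift of this double bond toward the ketone is harmless because step 4 passes through the common dienamine.

Step 4
Reactants: 9 rac-(E)-5-(7-methoxy-2-oxo-2H-chromen-6-yl)-3-methylpent-4-en-2-one; 10 but-3-en-2-one; 11 1-phenylethan-1-amine (as a single enantiomer, chosen for 6R in 15)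
Product: 15 (6R)-6-[(E)-2-(7-methoxy-2-oxo-2H-chromen-6-yl)ethenyl]-3,6-dimethylcyclohex-2-en-1-one, via ketimine 12 (not isolated), via keto imine adduct 13 (not isolated), via cyclohexenimine 14 (not isolated)
Conditions: 11 (1.05 equiv), TsOH·H2O (1 mol %), 4 Å molecular sieves, toluene, 40 °C; then 10 (1.3 equiv), 20 → 40 °C; then AcOH (0.3 equiv), 70 °C; then 20% aq AcOH, THF, 20 °C
Reagents that add atoms: water, O
Why: Condensation gives ketimine 12, whose conjugated secondary enamine tautomer (the racemic α-centre and any double-bond isomer of 9 converge on it) adds through its α-carbon to but-3-en-2-one in an aza-ene-type Michael reaction with internal N–H transfer (C5–C6 bond), after which imine 13 tautomerizes to the methylene enamine, which attacks the side-chain ketone; loss of water gives the C2=C3 bond and hydrolysis of 14 frees 15 and the amine. The closest known reaction type is the Michael addition of chiral 1-phenylethylamine imines of α-substituted ketones to enones (deracemizing alkylation) joined to a Stork-type enamine aldol condensation, together a Robinson-type [3+3] annulation closed from the α′-methyl of the original ketone. The ring closes in the 6-(enolendo)-exo-trig mode. The quaternary centre C6 is controlled by the auxiliary: the enone should approach the enamine face anti to the phenyl group of the amine in a compact cyclic transition state, with the enamine geometry that keeps the planar styryl group cis to N–H, and the amine enantiomer is chosen to deliver R at C6. Attack at the α-carbon instead of the benzylic vinylogous terminus is secured because only the α-carbon can reach the cyclic N–H transfer array. Closure from C2 instead of from the methyl of the new ketone is secured because nitrogen sits on C1, so the enamine is far more abundant than any ketone enol and meets the unhindered C3 carbonyl, while the sieves suppress transfer of the amine.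

Step 5
Reactants: 15 (6R)-6-[(E)-2-(7-methoxy-2-oxo-2H-chromen-6-yl)ethenyl]-3,6-dimethylcyclohex-2-en-1-one
Product: 16 (1R,6R)-6-[(E)-2-(7-methoxy-2-oxo-2H-chromen-6-yl)ethenyl]-3,6-dimethylcyclohex-2-en-1-ol
Conditions: (S)-2-methyl-CBS-oxazaborolidine (20 mol %), catecholborane (1.5 equiv), toluene, −78 °C; pH 7 buffer
Reagents that add atoms: none
Why: Corey–Bakshi–Shibata reduction, in which catalyst-controlled 1,2-hydride delivery to the carbonyl face on the side of the C6 methyl (quaternary C6 as the large flank) should set C1 as R with the hydroxyl cis to the styryl arm, without touching lactone or olefins.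

Step 6
Reactants: 16 (1R,6R)-6-[(E)-2-(7-methoxy-2-oxo-2H-chromen-6-yl)ethenyl]-3,6-dimethylcyclohex-2-en-1-ol
Product: 17 (1R,6R)-6-[(E)-2-(7-methoxy-2-oxo-2H-chromen-6-yl)ethenyl]-3,6-dimethylcyclohex-2-en-1-yl methyl carbonate
Conditions: ClCO2Me (2 equiv), pyridine, DMAP (10 mol %), CH2Cl2, 0 °C
Reagents that add atoms: methyl chloroformate, COC(=O)Cl
Why: O-acylation of the allylic alcohol should give the carbonate as leaving group with both stereocentres untouched.

Step 7
Reactants: 4 6-bromo-7-methoxy-2H-chromen-2-one
Product: 18 7-methoxy-6-(4,4,5,5-tetramethyl-1,3,2-dioxaborolan-2-yl)-2H-chromen-2-one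
Conditions: bis(pinacolato)diboron (1.2 equiv), PdCl2(dppf) (3 mol %), KOAc, 1,4-dioxane, 90 °C
Reagents that add atoms: bis(pinacolato)diboron, CC1(C)OB(OC1(C)C)B1OC(C)(C)C(C)(C)O1
Why: Miyaura borylation of the aryl bromide under acetate base should leave the lactone intact.

Step 8
Reactants: 17 (1R,6R)-6-[(E)-2-(7-methoxy-2-oxo-2H-chromen-6-yl)ethenyl]-3,6-dimethylcyclohex-2-en-1-yl methyl carbonate; 18 7-methoxy-6-(4,4,5,5-tetramethyl-1,3,2-dioxaborolan-2-yl)-2H-chromen-2-one
Product: 19 7-methoxy-6-[(E)-2-[(1R,2S)-2-(7-methoxy-2-oxo-2H-chromen-6-yl)-1,4-dimethylcyclohex-3-en-1-yl]ethenyl]-2H-chromen-2-one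
Conditions: Pd(PPh3)4 (5 mol %), K2CO3, THF/H2O 10:1, 60 °C
Reagents that add atoms: none
Why: Suzuki–Miyaura allyl–aryl coupling through a π-allylpalladium intermediate, in which ionization anti to the carbonate followed by transmetalation and inner-sphere reductive elimination at the secondary terminus should give net inversion, placing the coumarin trans to the styryl arm (benzylic carbon S) and leaving the quaternary centre untouched.

Compound list
1 | 5-bromo-2-hydroxy-4-methoxybenzaldehyde | O=Cc1cc(Br)c(OC)cc1O | starting material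
2 | ethyl (triphenylphosphoranylidene)acetate | CCOC(=O)C=P(c1ccccc1)(c1ccccc1)c1ccccc1 | starting material
3 | ethyl (E)-3-(5-bromo-2-hydroxy-4-methoxyphenyl)prop-2-enoate | CCOC(=O)/C=C/c1cc(Br)c(OC)cc1O | intermediate
4 | 6-bromo-7-methoxy-2H-chromen-2-one | COc1cc2oc(=O)ccc2cc1Br | intermediate
5 | (E)-but-2-en-1-ylmagnesium chloride | C/C=C/C[Mg]Cl | starting material
6 | N-methoxy-N-methylacetamide | CC(=O)N(C)OC | starting material
7 | chloromagnesium salt of 2-[methoxy(methyl)amino]-3-methylpent-4-en-2-ol | C=CC(C)C(C)(O[Mg]Cl)N(C)OC | intermediate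
8 | rac-3-methylpent-4-en-2-one | CC(=O)C(C)C=C | intermediate
9 | rac-(E)-5-(7-methoxy-2-oxo-2H-chromen-6-yl)-3-methylpent-4-en-2-one | COc1cc2oc(=O)ccc2cc1/C=C/C(C)C(C)=O | intermediate
10 | but-3-en-2-one | CC(=O)C=C | starting material
11 | 1-phenylethan-1-amine (single enantiomer; structures 11–14 do not show the hand of the amine) | CC(N)c1ccccc1 | starting material
12 | 7-methoxy-6-{(E)-3-methyl-4-[(1-phenylethyl)imino]pent-1-en-1-yl}-2H-chromen-2-one (C3 unassigned, in equilibrium with its conjugated secondary enamine) | COc1cc2oc(=O)ccc2cc1/C=C/C(C)C(C)=NC(C)c1ccccc1 | intermediate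
13 | 7-methoxy-6-[(1E,3R)-3-methyl-6-oxo-3-{1-[(1-phenylethyl)imino]ethyl}hept-1-en-1-yl]-2H-chromen-2-one | COc1cc2oc(=O)ccc2cc1/C=C/[C@@](C)(CCC(C)=O)C(C)=NC(C)c1ccccc1 | intermediate
14 | 7-methoxy-6-[(E)-2-{(1R)-1,4-dimethyl-2-[(1-phenylethyl)imino]cyclohex-3-en-1-yl}ethenyl]-2H-chromen-2-one | COc1cc2oc(=O)ccc2cc1/C=C/[C@@]1(C)CCC(C)=CC1=NC(C)c1ccccc1 | intermediate
15 | (6R)-6-[(E)-2-(7-methoxy-2-oxo-2H-chromen-6-yl)ethenyl]-3,6-dimethylcyclohex-2-en-1-one | COc1cc2oc(=O)ccc2cc1/C=C/[C@@]1(C)CCC(C)=CC1=O | intermediate
16 | (1R,6R)-6-[(E)-2-(7-methoxy-2-oxo-2H-chromen-6-yl)ethenyl]-3,6-dimethylcyclohex-2-en-1-ol | COc1cc2oc(=O)ccc2cc1/C=C/[C@@]1(C)CCC(C)=C[C@H]1O | intermediate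
17 | (1R,6R)-6-[(E)-2-(7-methoxy-2-oxo-2H-chromen-6-yl)ethenyl]-3,6-dimethylcyclohex-2-en-1-yl methyl carbonate | COc1cc2oc(=O)ccc2cc1/C=C/[C@@]1(C)CCC(C)=C[C@H]1OC(=O)OC | intermediate
18 | 7-methoxy-6-(4,4,5,5-tetramethyl-1,3,2-dioxaborolan-2-yl)-2H-chromen-2-one | COc1cc2oc(=O)ccc2cc1B1OC(C)(C)C(C)(C)O1 | intermediate
19 | 7-methoxy-6-[(E)-2-[(1R,2S)-2-(7-methoxy-2-oxo-2H-chromen-6-yl)-1,4-dimethylcyclohex-3-en-1-yl]ethenyl]-2H-chromen-2-one | COc1cc2oc(=O)ccc2cc1/C=C/[C@@]1(C)CCC(C)=C[C@@H]1c1cc2ccc(=O)oc2cc1OC | target

Total step count: 8. Longest linear sequence: 6 steps (1 or 2, then 3, 4, 5, 6, 8).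

Steps most likely to fail

Step 4. The enamine geometry or face may be controlled incompletely, which would erode the enantiomeric purity. The enone may also be attacked at the benzylic vinylogous terminus, or the amine may migrate to the new ketone so that the ring closes in the other aldol sense. Fallback: setting out from 9 and 10, an auxiliary-free Robinson-type annulation (Cs2CO3, Bu4NBr, toluene, 0 °C; then KOH, MeOH, 20 °C; then 1 M HCl to re-close the lactone) should give, in the flask, rac-3-[(E)-2-(7-methoxy-2-oxo-2H-chromen-6-yl)ethenyl]-3-methylheptane-2,6-dione F1 and from it rac-6-[(E)-2-(7-methoxy-2-oxo-2H-chromen-6-yl)ethenyl]-3,6-dimethylcyclohex-2-en-1-one F2. The reduction of step 5 then serves as a resolution: the (S)-catalyst should convert the two enantiomers into diastereomeric (1R) alcohols, 16 and (1R,6S)-6-[(E)-2-(7-methoxy-2-oxo-2H-chromen-6-yl)ethenyl]-3,6-dimethylcyclohex-2-en-1-ol F3, which are separated by chromatography. The route is rejoined at 16.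

Step 8. Transmetalation may be slow at the hindered π-allyl complex, so that β-hydride elimination to a diene, attack at the tertiary allyl terminus, or loss of the inversion through allyl exchange between palladium centres can compete. Fallback: setting out from 17 and bromide 4 (boronate 18 is then not needed), a nickel-catalysed reductive cross-electrophile coupling (NiBr2(dme), 4,4'-di-tert-butyl-2,2'-bipyridine, Zn, DMA, 40 °C) should form the same aryl–C bond without an organoboron partner and return directly to 19. Oxidative addition of zerovalent nickel anti to the carbonate and reductive elimination at nickel are expected to give the same net inversion.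

Step 3. The terminal double bond of 8 may migrate into conjugation with the ketone under the basic, palladium hydride-containing conditions before arylation, which removes the Heck-active olefin. Fallback: setting out from 5, addition to acetaldehyde (THF, −78 °C) should give 3-methylpent-4-en-2-ol F4, which cannot isomerize in this way. Heck reaction of F4 with 4 under the conditions of step 3 should give (E)-5-(7-methoxy-2-oxo-2H-chromen-6-yl)-3-methylpent-4-en-2-ol F5, and oxidation with Dess–Martin periodinane (CH2Cl2, 20 °C) returns to 9.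

Further compounds
F1 | step 4 | rac-3-[(E)-2-(7-methoxy-2-oxo-2H-chromen-6-yl)ethenyl]-3-methylheptane-2,6-dione | COc1cc2oc(=O)ccc2cc1/C=C/C(C)(CCC(C)=O)C(C)=O
F2 | step 4 | rac-6-[(E)-2-(7-methoxy-2-oxo-2H-chromen-6-yl)ethenyl]-3,6-dimethylcyclohex-2-en-1-one | COc1cc2oc(=O)ccc2cc1/C=C/C1(C)CCC(C)=CC1=O
F3 | step 4 | (1R,6S)-6-[(E)-2-(7-methoxy-2-oxo-2H-chromen-6-yl)ethenyl]-3,6-dimethylcyclohex-2-en-1-ol | COc1cc2oc(=O)ccc2cc1/C=C/[C@]1(C)CCC(C)=C[C@H]1O
F0 | step 8 | none | none
F4 | step 3 | 3-methylpent-4-en-2-ol (mixture of diastereomers) | CC(O)C(C)C=C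
F5 | step 3 | (E)-5-(7-methoxy-2-oxo-2H-chromen-6-yl)-3-methylpent-4-en-2-ol (mixture of diastereomers) | COc1cc2oc(=O)ccc2cc1/C=C/C(C)C(C)O
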